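The piperidine is traced back to a pyridine, because in ring A the oxygens on C5 and C7 flank C6, the carbon that carries C2' next to N1'. While N1' is still aromatic it can hold palladium in five-membered palladacycles that reach only these two C–H bonds. In one operation the key step turns a para-oxygenated 2-arylpyridine into the full phloroglucinol pattern. It forms C5–O and C7–O as acetates while the future O1 on C8a keeps a different (benzyl) label. The precursor, 2-[4-(benzyloxy)phenyl]pyridine, comes from one Suzuki coupling. Asymmetric pyridinium hydrogenation later sets (R)-C2', and the lone free C8a phenol dictates the direction of pyranone closure.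

Key step: step 2

Remark: flavone numbering (O1, C2 to C8a, primes for the piperidine) is used for all intermediates.
Assumption: the SynPhos enantiomer is chosen to deliver the (R)-piperidine from 9. Both hands of the ligand are equally available.

Step 1
Reactants: 1 4-(benzyloxy)phenylboronic acid; 2 2-bromopyridine
Product: 3 2-[4-(benzyloxy)phenyl]pyridine
Conditions: Pd(PPh3)4 (3 mol %), K2CO3, 1,4-dioxane/H2O, 90 °C
Reagents that add atoms: none
Why: Suzuki–Miyaura coupling with the pyridine as the halide partner (fast oxidative addition to zerovalent palladium, no unstable 2-pyridylboron species) and an electron-rich, unhindered boronic acid is routine, and the benzyl ether is inert.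

Step 2
Reactants: 3 2-[4-(benzyloxy)phenyl]pyridine; 4 (diacetoxyiodo)benzene
Product: 6 5-(benzyloxy)-2-(pyridin-2-yl)-1,3-phenylene diacetate, via monoacetate 5 (not isolated)
Conditions: Pd(OAc)2 (10 mol %), PhI(OAc)2 (3.5 equiv, two portions), AcOH/Ac2O 1:1, 100 °C
Reagents that add atoms: (diacetoxyiodo)benzene 4, CC(=O)OI(OC(C)=O)c1ccccc1
Why: The pyridine nitrogen of 3 binds Pd(OAc)2, and concerted metalation–deprotonation of the neighbouring aryl C–H gives a five-membered palladacycle (Pd, N1', C2', C6, C5), which PhI(OAc)2 oxidises to tetravalent palladium before C–O reductive elimination releases monoacetate 5 and divalent palladium. Rotation about the C6–C2' axis then presents the remaining ortho C–H (C7), and the same cycle gives 6. The closest known reaction type is the pyridine-directed ortho C–H acetoxylation of 2-arylpyridines with a trivalent iodine oxidant, for which twofold reaction with surplus oxidant is established. No ring is closed and no stereocentre is created. The step needs site selectivity, secured by the chelate size because the C–H bonds beside the benzyloxy group (future C4a and C8) lie beyond the reach of nitrogen-bound palladium, and it needs exhaustive reaction, secured by more than three equivalents of oxidant added in portions. Ac2O as co-solvent keeps both new oxygens acetylated, so no free 2-pyridylphenol can sequester palladium as an N,O-chelate or be over-oxidised, and the benzyl ether carries no donor that could bring the metal to its own C–H bonds.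

Step 3
Reactants: 6 5-(benzyloxy)-2-(pyridin-2-yl)-1,3-phenylene diacetate
Product: 8 2-[4-(benzyloxy)-2,6-dimethoxyphenyl]pyridine, via resorcinol 7 (not isolated)
Conditions: K2CO3, MeOH, rt; evaporate; Me2SO4 (2.2 equiv), K2CO3, acetone, 50 °C
Reagents that add atoms: dimethyl sulfate, COS(=O)(=O)OC
Why: Base-catalysed methanolysis frees resorcinol 7 and a Williamson etherification caps both phenoxides, which are far better nucleophiles than the shielded pyridine nitrogen as long as Me2SO4 is limited to about two equivalents; methyl ethers are chosen because they survive quaternisation, both hydrogenations, BF3 and the amide base.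

Step 4
Reactants: 8 2-[4-(benzyloxy)-2,6-dimethoxyphenyl]pyridine
Product: 9 1-benzyl-2-[4-(benzyloxy)-2,6-dimethoxyphenyl]pyridinium bromide
Conditions: BnBr (3 equiv), MeCN, 85 °C (sealed tube)
Reagents that add atoms: benzyl bromide, BrCc1ccccc1
Why: Menshutkin quaternisation with a reactive benzylic halide activates the heterocycle for hydrogenation and blocks catalyst poisoning by nitrogen, and the N-benzyl group is chosen so that it leaves together with the O-benzyl group in step 6.

Step 5
Reactants: 9 1-benzyl-2-[4-(benzyloxy)-2,6-dimethoxyphenyl]pyridinium bromide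
Product: 10 (2R)-1-benzyl-2-[4-(benzyloxy)-2,6-dimethoxyphenyl]piperidine
Conditions: [Ir(cod)Cl]2 (1 mol %), SynPhos (2.2 mol %) of the hand that gives the (R)-piperidine, H2 (40 bar), toluene/CH2Cl2 1:1, 30 °C; aq. Na2CO3
Reagents that add atoms: none
Why: Iridium-catalysed asymmetric hydrogenation of N-benzyl-2-arylpyridinium salts is a known reaction class: stepwise hydride addition and enamine–iminium tautomerisation lead to a cyclic C2'=N1' iminium ion, and the chiral iridium hydride formed with SynPhos delivers hydride to one of its faces, which sets (R)-C2', while the aryl ethers are inert to the homogeneous catalyst.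

Step 6
Reactants: 10 (2R)-1-benzyl-2-[4-(benzyloxy)-2,6-dimethoxyphenyl]piperidine
Product: 12 3,5-dimethoxy-4-[(2R)-1-methylpiperidin-2-yl]phenol, via secondary aminophenol 11 (not isolated)
Conditions: H2 (1 atm), Pd(OH)2/C, MeOH, rt; then 37 % aq. HCHO (1.2 equiv), H2, rt
Reagents that add atoms: formaldehyde, C=O
Why: Hydrogenolysis removes the N-benzyl and O-benzyl groups together (the endocyclic C2'–N1' bond is shielded by two ortho methoxy groups), and catalytic reductive amination of 11 with little more than one equivalent of formaldehyde methylates N1' without touching C2' and leaves little aldehyde for aminomethylation of the activated ring.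

Step 7
Reactants: 12 3,5-dimethoxy-4-[(2R)-1-methylpiperidin-2-yl]phenol
Product: 14 1-{6-hydroxy-2,4-dimethoxy-3-[(2R)-1-methylpiperidin-2-yl]phenyl}ethan-1-one, via aryl acetate 13 (not isolated)
Conditions: Ac2O (1.5 equiv), BF3·OEt2 (5 equiv), CH2Cl2, 0 → 40 °C; aq. Na2CO3
Reagents that add atoms: acetic anhydride, CC(=O)OC(C)=O
Why: O-acetylation followed by BF3-promoted Fries/Friedel–Crafts acyl transfer can only reach the two equivalent positions ortho to the C8a oxygen, boron chelation between that oxygen and the new carbonyl stops the reaction after one acylation and spares the neighbouring methoxy group, and the amine is masked as its BF3 adduct, as is known for piperidinyl-substituted phloroglucinol ethers.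

Step 8
Reactants: 14 1-{6-hydroxy-2,4-dimethoxy-3-[(2R)-1-methylpiperidin-2-yl]phenyl}ethan-1-one; 15 benzoyl chloride
Product: 17 5,7-dimethoxy-6-[(2R)-1-methylpiperidin-2-yl]-2-phenyl-4H-chromen-4-one, via 1,3-diketone 16 (not isolated)
Conditions: LiN(SiMe3)2 (3.5 equiv), THF, −78 → −10 °C; BzCl (1.05 equiv), −78 °C → rt; crude 16 in AcOH/conc. HCl, 40 °C
Reagents that add atoms: benzoyl chloride 15, O=C(Cl)c1ccccc1
Why: Claisen-type C-benzoylation of the lithium phenoxide–enolate dianion of 14 (the direct variant of the Baker–Venkataraman synthesis) gives diketone 16, whose acid-catalysed cyclodehydration can close ring C only through the free C8a–OH because the C5 oxygen is still a methyl ether, which fixes the 6-substituted flavone; C2'–H is far too weakly acidic for the amide base.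

Step 9
Reactants: 17 5,7-dimethoxy-6-[(2R)-1-methylpiperidin-2-yl]-2-phenyl-4H-chromen-4-one
Product: 18 5,7-dihydroxy-6-[(2R)-1-methylpiperidin-2-yl]-2-phenyl-4H-chromen-4-one (target)
Conditions: BBr3 (6 equiv), CH2Cl2, −78 °C → rt; ice-water, aq. NaHCO3 (pH 8)
Reagents that add atoms: none
Why: Lewis-acid ether cleavage with BBr3 (carbonyl-chelation-assisted at C5–OMe, ordinary at C7–OMe, extra equivalents for N1' and the C4 carbonyl) runs anhydrously at or below room temperature, so neither a Wessely–Moser ring opening and reclosure, which would move the piperidine from C6 to C8, nor thermal ionisation of the C2'–N1' bond, which would erode the configuration, should intervene.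

Compound list
1 | 4-(benzyloxy)phenylboronic acid | OB(O)c1ccc(OCc2ccccc2)cc1 | starting material
2 | 2-bromopyridine | Brc1ccccn1 | starting material
3 | 2-[4-(benzyloxy)phenyl]pyridine | c1ccc(nc1)-c1ccc(OCc2ccccc2)cc1 | intermediate
4 | (diacetoxyiodo)benzene | CC(=O)OI(OC(C)=O)c1ccccc1 | starting material
5 | 5-(benzyloxy)-2-(pyridin-2-yl)phenyl acetate | CC(=O)Oc1cc(OCc2ccccc2)ccc1-c1ccccn1 | intermediate (not isolated)
6 | 5-(benzyloxy)-2-(pyridin-2-yl)-1,3-phenylene diacetate | CC(=O)Oc1cc(OCc2ccccc2)cc(OC(C)=O)c1-c1ccccn1 | intermediate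
7 | 5-(benzyloxy)-2-(pyridin-2-yl)benzene-1,3-diol | Oc1cc(OCc2ccccc2)cc(O)c1-c1ccccn1 | intermediate (not isolated)
8 | 2-[4-(benzyloxy)-2,6-dimethoxyphenyl]pyridine | COc1cc(OCc2ccccc2)cc(OC)c1-c1ccccn1 | intermediate
9 | 1-benzyl-2-[4-(benzyloxy)-2,6-dimethoxyphenyl]pyridinium bromide | COc1cc(OCc2ccccc2)cc(OC)c1-c1cccc[n+]1Cc1ccccc1.[Br-] | intermediate
10 | (2R)-1-benzyl-2-[4-(benzyloxy)-2,6-dimethoxyphenyl]piperidine | c1ccccc1CN1CCCC[C@@H]1c1c(OC)cc(OCc2ccccc2)cc1OC | intermediate
11 | 3,5-dimethoxy-4-[(2R)-piperidin-2-yl]phenol | N1CCCC[C@@H]1c1c(OC)cc(O)cc1OC | intermediate (not isolated)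
12 | 3,5-dimethoxy-4-[(2R)-1-methylpiperidin-2-yl]phenol | CN1CCCC[C@@H]1c1c(OC)cc(O)cc1OC | intermediate
13 | 3,5-dimethoxy-4-[(2R)-1-methylpiperidin-2-yl]phenyl acetate | CN1CCCC[C@@H]1c1c(OC)cc(OC(C)=O)cc1OC | intermediate (not isolated)
14 | 1-{6-hydroxy-2,4-dimethoxy-3-[(2R)-1-methylpiperidin-2-yl]phenyl}ethan-1-one | CN1CCCC[C@@H]1c1c(OC)cc(O)c(C(C)=O)c1OC | intermediate
15 | benzoyl chloride | O=C(Cl)c1ccccc1 | starting material
16 | 1-{6-hydroxy-2,4-dimethoxy-3-[(2R)-1-methylpiperidin-2-yl]phenyl}-3-phenylpropane-1,3-dione | CN1CCCC[C@@H]1c1c(OC)cc(O)c(C(=O)CC(=O)c2ccccc2)c1OC | intermediate (not isolated)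
17 | 5,7-dimethoxy-6-[(2R)-1-methylpiperidin-2-yl]-2-phenyl-4H-chromen-4-one | CN1CCCC[C@@H]1c1c(OC)cc2oc(-c3ccccc3)cc(=O)c2c1OC | intermediate
18 | 5,7-dihydroxy-6-[(2R)-1-methylpiperidin-2-yl]-2-phenyl-4H-chromen-4-one | CN1CCCC[C@@H]1c1c(O)cc2oc(-c3ccccc3)cc(=O)c2c1O | target

Total step count: 9. Longest linear sequence: 9 steps (1 and 2 to 18).

Steps most likely to fail

Step 5. Hydride delivery to the cyclic iminium stage may be slow or poorly face-selective, because the doubly ortho-substituted aryl group is twisted out of conjugation and crowds C2'. The same crowding may also retard the quaternisation of step 4. The fallback replaces asymmetric catalysis by racemic reduction and resolution; it sets out from 8 and comes back at 12, replacing steps 4 to 6.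
- Compound 8 is N-methylated with the small, powerful electrophile MeOTf (CH2Cl2, rt) to 2-[4-(benzyloxy)-2,6-dimethoxyphenyl]-1-methylpyridinium trifluoromethanesulfonate F1.
- Exhaustive heterogeneous hydrogenation (H2, 5 bar, PtO2, AcOH, then Pd/C in the same vessel; aq. Na2CO3) saturates the heterocycle and removes the O-benzyl group. This gives racemic 3,5-dimethoxy-4-(1-methylpiperidin-2-yl)phenol F2.
- Preparative chromatography on a chiral stationary phase separates the enantiomers, and the (R)-enantiomer is 12.

Step 2. The reaction may stall after the first acetoxylation, because the second cyclopalladation demands near coplanarity of the pyridine with a ring that now bears an ortho substituent. Long heating with the oxidant may also degrade the benzyl ether. The fallback cross-couples a ring A that already carries all three oxygens; it sets out from 2 and comes back at 8, replacing steps 1 to 3.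
- Commercial 2-bromo-1,3-dimethoxybenzene (COc1cccc(OC)c1Br) is borylated at its only unhindered C–H ([Ir(OMe)(cod)]2, 4,4'-di-tert-butyl-2,2'-bipyridine, B2pin2, THF, 80 °C). This gives 2-(4-bromo-3,5-dimethoxyphenyl)-4,4,5,5-tetramethyl-1,3,2-dioxaborolane F3.
- Oxidation (H2O2, NaOH) gives 4-bromo-3,5-dimethoxyphenol F4.
- Benzylation (BnBr, K2CO3, DMF) gives 5-(benzyloxy)-2-bromo-1,3-dimethoxybenzene F5.
- Magnesium insertion in the presence of LiCl and ZnCl2 (THF, rt) gives [4-(benzyloxy)-2,6-dimethoxyphenyl]zinc chloride F6.
- Negishi coupling of F6 with 2 (Pd2(dba)3, SPhos, THF, 60 °C) gives 8.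

Step 7. Three things may go wrong:
- C-acylation may lag behind O-acetylation.
- The Lewis acid may demethylate the ether beside the new carbonyl and so erase the distinction between the oxygens.
- Reversible ionisation of the C2'–N1' bond on the very electron-rich ring may erode the configuration if heating is needed.

The fallback replaces Lewis-acid acylation and diketone chemistry by halogenation and palladium-catalysed carbonylative annulation; it sets out from 12 and comes back at 17, replacing steps 7 and 8.
- N-Iodosuccinimide (1.0 equiv, CF3CO2H 1 equiv to protonate the amine, MeCN, 0 °C) iodinates one of the two equivalent free ring positions. This gives 2-iodo-3,5-dimethoxy-4-[(2R)-1-methylpiperidin-2-yl]phenol F7.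
- Carbonylative Sonogashira coupling with phenylacetylene (CO 1 atm, PdCl2(PPh3)2, Et2NH, 60 °C) passes through 1-{6-hydroxy-2,4-dimethoxy-3-[(2R)-1-methylpiperidin-2-yl]phenyl}-3-phenylprop-2-yn-1-one F8.
- In the amine medium F8 undergoes 6-endo conjugate addition of the C8a phenol and delivers 17.

Further compounds
F1 | step 5 | 2-[4-(benzyloxy)-2,6-dimethoxyphenyl]-1-methylpyridinium trifluoromethanesulfonate | COc1cc(OCc2ccccc2)cc(OC)c1-c1cccc[n+]1C.[O-]S(=O)(=O)C(F)(F)F
F2 | step 5 | racemic 3,5-dimethoxy-4-(1-methylpiperidin-2-yl)phenol | CN1CCCCC1c1c(OC)cc(O)cc1OC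
F3 | step 2 | 2-(4-bromo-3,5-dimethoxyphenyl)-4,4,5,5-tetramethyl-1,3,2-dioxaborolane | COc1cc(B2OC(C)(C)C(C)(C)O2)cc(OC)c1Br
F4 | step 2 | 4-bromo-3,5-dimethoxyphenol | COc1cc(O)cc(OC)c1Br
F5 | step 2 | 5-(benzyloxy)-2-bromo-1,3-dimethoxybenzene | COc1cc(OCc2ccccc2)cc(OC)c1Br
F6 | step 2 | [4-(benzyloxy)-2,6-dimethoxyphenyl]zinc chloride | COc1cc(OCc2ccccc2)cc(OC)c1[Zn]Cl
F7 | step 7 | 2-iodo-3,5-dimethoxy-4-[(2R)-1-methylpiperidin-2-yl]phenol | CN1CCCC[C@@H]1c1c(OC)cc(O)c(I)c1OC
F8 | step 7 | 1-{6-hydroxy-2,4-dimethoxy-3-[(2R)-1-methylpiperidin-2-yl]phenyl}-3-phenylprop-2-yn-1-one | CN1CCCC[C@@H]1c1c(OC)cc(O)c(C(=O)C#Cc2ccccc2)c1OC
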